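**Retrosynthetic overview**
- The plan rests on ring-fusion carbon C8 of the dioxabicyclo[3.3.0]octane. C8 bears the oxymethylene C9 and is bonded to C8'. The neighbour of C8', C7', is benzylic to syringyl ring C, and C7 (benzylic to ring B) is linked to C9' through the other ring oxygen.
- Cutting C8–C8' and C7'–O opens both oxolanes to a 1-aryl-2,3-epoxypropyl cinnamyl ether, in which the epoxide is the source of the C8 radical and the alkene C8'=C7' is the acceptor. Oxolane C7/O/C9'/C8'/C8 forms first and oxolane C8/C9/O/C7'/C8' second, in the same flask.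
- The ether comes from an erythro epoxy alcohol (vinyl Grignard addition, then kinetic-resolution epoxidation, which sets C7) and a silyl-protected sinapyl bromide.
- The side chain is added last. The freed ring B phenol is converted to an aryloxyacetyl oxazolidinone, an auxiliary-controlled anti-aldol with O-benzylvanillin forms C7''–C8'', and reduction and deprotection follow.

Key step: step 8

Remark on locants: C7–C9 belong to the ring B half of the bicycle, C7'–C9' to the ring C half, and C7''–C9'' to the glycerol chain on ring A. The target reads as 7R,8S,7'R,8'S (exo,exo) and 7''R,8''S (erythro).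
Assumption: the magnesium enolate of the aryloxyacetyl imide is taken to react in the chelated form known for simple N-acyl oxazolidinones, and this fixes the choice of the (S)-auxiliary.

Step 1
Reactants: 1 4-(benzyloxy)-3-methoxybenzaldehyde (O-benzylvanillin); 2 vinylmagnesium bromide
Product: 3 rac-1-[4-(benzyloxy)-3-methoxyphenyl]prop-2-en-1-ol
Conditions: THF, 0 °C; aq NH4Cl
Reagents that add atoms: none
Why: Grignard 1,2-addition to a non-enolisable aromatic aldehyde, giving the carbinol centre as a racemate that is resolved in step 2.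

Step 2
Reactants: 3 rac-1-[4-(benzyloxy)-3-methoxyphenyl]prop-2-en-1-ol
Product: 4 (S)-[4-(benzyloxy)-3-methoxyphenyl][(R)-oxiran-2-yl]methanol (erythro)
Conditions: Ti(OiPr)4 (0.15 equiv), L-(+)-DIPT (0.2 equiv), t-BuOOH (0.45 equiv), 4 Å MS, CH2Cl2, −20 °C
Reagents that add atoms: tert-butyl hydroperoxide, CC(C)(C)OO
Why: Sharpless kinetic-resolution epoxidation, in which L-(+)-DIPT makes the (R)-enantiomer of 3 react much faster and hydroxyl-directed oxygen delivery gives the erythro epoxy alcohol, so stopping short of half conversion should give 4 with C7 in the required sense (the slow enantiomer is removed by chromatography, and the epoxide centre is erased in step 8).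

Step 3
Reactants: 5 sinapic acid
Product: 6 methyl (E)-sinapate
Conditions: MeOH, H2SO4 (cat.), reflux
Reagents that add atoms: methanol, CO
Why: Fischer esterification, to which the phenol and the conjugated alkene are inert.

Step 4
Reactants: 6 methyl (E)-sinapate
Product: 7 methyl (E)-3-[3,5-dimethoxy-4-(triisopropylsilyloxy)phenyl]acrylate
Conditions: TIPSCl, imidazole, DMF, rt
Reagents that add atoms: chlorotriisopropylsilane, CC(C)[Si](Cl)(C(C)C)C(C)C
Why: Imidazole-promoted silylation of the phenol, giving a bulky silyl ether that should survive hydride, alkoxide, trivalent titanium, hydrogenolysis and carbonate base and that keeps the para oxygen electron-releasing for step 8.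

Step 5
Reactants: 7 methyl (E)-3-[3,5-dimethoxy-4-(triisopropylsilyloxy)phenyl]acrylate
Product: 8 (E)-3-[3,5-dimethoxy-4-(triisopropylsilyloxy)phenyl]prop-2-en-1-ol
Conditions: i-Bu2AlH (2.5 equiv), CH2Cl2, −78 °C
Reagents that add atoms: none
Why: 1,2-Reduction of an α,β-unsaturated ester with i-Bu2AlH, which leaves the (E)-alkene and the aryl silyl ether untouched.

Step 6
Reactants: 8 (E)-3-[3,5-dimethoxy-4-(triisopropylsilyloxy)phenyl]prop-2-en-1-ol
Product: 9 (E)-3-[3,5-dimethoxy-4-(triisopropylsilyloxy)phenyl]prop-2-enyl bromide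
Conditions: CBr4, PPh3, CH2Cl2, −20 → 0 °C; pentane trituration, used at once
Reagents that add atoms: tetrabromomethane, BrC(Br)(Br)Br
Why: Appel bromination, an SN2 displacement of the oxyphosphonium ion under neutral conditions, which avoids the acid that would ionise the electron-rich cinnamyl system.

Step 7
Reactants: 4 erythro epoxy alcohol; 9 cinnamyl bromide
Product: 10 (R)-2-[(S)-[4-(benzyloxy)-3-methoxyphenyl]{[(E)-3-(3,5-dimethoxy-4-triisopropylsilyloxyphenyl)prop-2-enyl]oxy}methyl]oxirane
Conditions: NaH, Bu4NI (cat.), THF–DMF, 0 °C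
Reagents that add atoms: none
Why: Williamson etherification in which the sodium alkoxide of 4 attacks the primary allylic bromide without breaking any bond to C7, while the aprotic medium, low temperature and very reactive electrophile should suppress Payne-type epoxide migration.

Step 8
Reactants: 10 epoxypropyl cinnamyl ether
Product: 13 exo,exo-furofuran (7R,8S,7'R,8'S) bearing O-benzyl on ring B plus O-triisopropylsilyl on ring C, via bis-titanium oxolane 11 (not isolated), via benzylic iodide 12 (not isolated)
Conditions: Cp2TiCl2 (3 equiv), Zn dust, THF, rt, the green Cp2TiCl solution added dropwise to 10 under Ar; then I2 (1.5 equiv), rt → 45 °C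
Reagents that add atoms: none
Why: Cp2TiCl (trivalent titanium) transfers one electron to the terminal epoxide and breaks its C8–O bond, which gives the secondary C8 radical with a titanium alkoxide on C9; this is the reductive epoxide opening of the Nugent–RajanBabu type, and its combination with radical cyclisation and an iodine finish is the known entry to 2,6-diaryl furofurans. The radical adds to C8' of the cinnamyl alkene in a 5-exo-trig closure (first oxolane: C7, O, C9', C8', C8), preferred over 6-endo attack because it is the kinetically favoured mode and delivers the C7' radical stabilised by ring C. In the chair-like Beckwith–Houk transition state the ring B aryl on C7 lies pseudo-equatorial, so the one centre already present fixes C8 (C9 trans to the aryl) and C8' (C7' cis to C9), that is the cis ring fusion. A second Cp2TiCl captures the C7' radical as 11, and iodine cleaves the carbon–titanium bond to iodide 12, which ionises readily because of the para silyloxy group. The C9 titanium alkoxide then closes the second oxolane (C8, C9, O, C7', C8') in a 5-exo-tet or cation-capture mode, and C7' is set by the folded bicycle, which places ring C on the convex exo face whatever the configuration of 12. The step therefore needs 1,5-cis and 2,5-trans selectivity in the radical closure and exo selectivity at C7'; the bulky aryl on C7 secures the first two and the planar electron-rich benzylic cation the third.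

Step 9
Reactants: 13 protected furofuran
Product: 14 furofuran with free ring B phenol (ring C still O-triisopropylsilyl)
Conditions: H2 (1 atm), 10% Pd/C, EtOAc, rt, stopped at consumption of 13
Reagents that add atoms: none
Why: Catalytic hydrogenolysis of an aryl benzyl ether, which is cleaved far faster than the benzylic C–O bonds of the bicycle at one atmosphere in a neutral solvent and leaves the silyl ether intact.

Step 10
Reactants: 15 (S)-4-benzyloxazolidin-2-one; 16 bromoacetyl bromide
Product: 17 (S)-4-benzyl-3-(2-bromoacetyl)oxazolidin-2-one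
Conditions: n-BuLi, THF, −78 °C; then 16
Reagents that add atoms: none
Why: N-Acylation of the lithiated oxazolidinone, in which the acyl bromide reacts far faster than the alkyl bromide at low temperature.

Step 11
Reactants: 14 ring B phenol; 17 bromoacetyl imide
Product: 18 (S)-4-benzyl-3-(aryloxyacetyl)oxazolidin-2-one (aryl = ring B of the furofuran)
Conditions: K2CO3, acetone, rt
Reagents that add atoms: none
Why: Williamson-type O-alkylation of the phenoxide with an α-bromo imide, a very fast SN2 partner, under a base too weak to cleave the imide or the hindered aryl silyl ether.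

Step 12
Reactants: 18 aryloxyacetyl imide; 1 O-benzylvanillin
Product: 19 (2R,3R) anti-aldol adduct as its C7'' trimethylsilyl ether
Conditions: MgCl2 (0.2 equiv), Et3N (2 equiv), TMSCl (1.5 equiv), EtOAc, rt
Reagents that add atoms: chlorotrimethylsilane, C[Si](C)(C)Cl
Why: Magnesium halide-catalysed direct anti-aldol of a chiral N-acyl oxazolidinone with a non-enolisable aromatic aldehyde, in which Et3N soft-enolises the MgCl2-chelated imide to the Z-enolate, the face opposite the auxiliary benzyl group adds to 1 through a boat-like closed transition state, and TMSCl traps the aldolate, so that C8'' and C7'' are set as the anti (erythro) pair.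

Step 13
Reactants: 19 silylated aldol adduct
Product: 20 (7''R,8''S) primary alcohol with C7'' O-trimethylsilyl, ring C O-triisopropylsilyl, ring A O-benzyl
Conditions: LiBH4, MeOH (2 equiv), THF, 0 °C
Reagents that add atoms: none
Why: Reductive removal of the oxazolidinone with LiBH4, which attacks the exocyclic imide carbonyl and takes it to the primary alcohol C9'' without touching C8'', while the silyl ether on C7'' blocks retro-aldol cleavage (any silyl migration to C9'' is harmless because step 14 removes all silicon).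

Step 14
Reactants: 20 bis-silylated alcohol
Product: 21 (7''R,8''S) diol with free ring C phenol, ring A still O-benzyl
Conditions: Bu4NF, AcOH (2.5 equiv each), THF, 0 °C → rt
Reagents that add atoms: none
Why: Fluoride desilylation buffered with acetic acid removes both silyl groups and should spare the benzylic alcohol, the benzylic ethers and the liberated phenol.

Step 15
Reactants: 21 mono-benzyl ether
Product: 22 target
Conditions: H2 (1 atm), 10% Pd/C, EtOAc–EtOH, rt, stopped at consumption of 21
Reagents that add atoms: none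
Why: Catalytic hydrogenolysis of the last aryl benzyl ether under neutral conditions, a standard end step for arylglycerol β-aryl ethers, in which the benzylic alcohol and the benzylic ethers of the bicycle react much more slowly.

**Compound list**
1 | 4-(benzyloxy)-3-methoxybenzaldehyde | COc1cc(C=O)ccc1OCc1ccccc1 | starting material
2 | vinylmagnesium bromide | C=C[Mg]Br | starting material
3 | rac-1-[4-(benzyloxy)-3-methoxyphenyl]prop-2-en-1-ol | COc1cc(C(O)C=C)ccc1OCc1ccccc1 | intermediate
4 | (S)-[4-(benzyloxy)-3-methoxyphenyl][(R)-oxiran-2-yl]methanol | COc1cc([C@H](O)[C@H]2CO2)ccc1OCc1ccccc1 | intermediate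
5 | sinapic acid | COc1cc(/C=C/C(=O)O)cc(OC)c1O | starting material
6 | methyl (E)-sinapate | COC(=O)/C=C/c1cc(OC)c(O)c(OC)c1 | intermediate
7 | methyl (E)-3-[3,5-dimethoxy-4-(triisopropylsilyloxy)phenyl]acrylate | COC(=O)/C=C/c1cc(OC)c(O[Si](C(C)C)(C(C)C)C(C)C)c(OC)c1 | intermediate
8 | (E)-3-[3,5-dimethoxy-4-(triisopropylsilyloxy)phenyl]prop-2-en-1-ol | OC/C=C/c1cc(OC)c(O[Si](C(C)C)(C(C)C)C(C)C)c(OC)c1 | intermediate
9 | (E)-3-[3,5-dimethoxy-4-(triisopropylsilyloxy)phenyl]prop-2-enyl bromide | BrC/C=C/c1cc(OC)c(O[Si](C(C)C)(C(C)C)C(C)C)c(OC)c1 | intermediate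
10 | erythro 1-aryl-2,3-epoxypropyl (E)-cinnamyl ether (7S, epoxide CH R) | COc1cc([C@H](OC/C=C/c2cc(OC)c(O[Si](C(C)C)(C(C)C)C(C)C)c(OC)c2)[C@H]2CO2)ccc1OCc1ccccc1 | intermediate
11 | 2-aryl oxolane with CH2OTiCp2Cl on C8 and CH(TiCp2Cl)aryl on C8' (C7' unassigned; Cp rings written σ-bonded) | COc1cc([C@@H]2OC[C@@H](C([Ti](Cl)(C3C=CC=C3)C3C=CC=C3)c3cc(OC)c(O[Si](C(C)C)(C(C)C)C(C)C)c(OC)c3)[C@H]2CO[Ti](Cl)(C2C=CC=C2)C2C=CC=C2)ccc1OCc1ccccc1 | intermediate
12 | same oxolane with iodide on C7' and CH2OTiCp2Cl on C8 (C7' unassigned) | COc1cc([C@@H]2OC[C@@H](C(I)c3cc(OC)c(O[Si](C(C)C)(C(C)C)C(C)C)c(OC)c3)[C@H]2CO[Ti](Cl)(C2C=CC=C2)C2C=CC=C2)ccc1OCc1ccccc1 | intermediate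
13 | (1R,3aS,4R,6aS)-1-[4-(benzyloxy)-3-methoxyphenyl]-4-[3,5-dimethoxy-4-(triisopropylsilyloxy)phenyl]tetrahydro-1H,3H-furo[3,4-c]furan | COc1cc([C@@H]2OC[C@@H]3[C@H]2CO[C@H]3c2cc(OC)c(O[Si](C(C)C)(C(C)C)C(C)C)c(OC)c2)ccc1OCc1ccccc1 | intermediate
14 | the same furofuran with free ring B phenol | COc1cc([C@@H]2OC[C@@H]3[C@H]2CO[C@H]3c2cc(OC)c(O[Si](C(C)C)(C(C)C)C(C)C)c(OC)c2)ccc1O | intermediate
15 | (S)-4-benzyloxazolidin-2-one | O=C1N[C@@H](Cc2ccccc2)CO1 | starting material
16 | bromoacetyl bromide | BrCC(=O)Br | starting material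
17 | (S)-4-benzyl-3-(2-bromoacetyl)oxazolidin-2-one | O=C1OC[C@H](Cc2ccccc2)N1C(=O)CBr | intermediate
18 | (S)-4-benzyl-3-(aryloxyacetyl)oxazolidin-2-one, aryl = ring B of 14 | COc1cc([C@@H]2OC[C@@H]3[C@H]2CO[C@H]3c2cc(OC)c(O[Si](C(C)C)(C(C)C)C(C)C)c(OC)c2)ccc1OCC(=O)N1[C@@H](Cc2ccccc2)COC1=O | intermediate
19 | (2R,3R)-2-aryloxy-3-[4-(benzyloxy)-3-methoxyphenyl]-3-(trimethylsilyloxy)propanoyl imide of 15 | COc1cc([C@@H](O[Si](C)(C)C)[C@H](C(=O)N2[C@@H](Cc3ccccc3)COC2=O)Oc2ccc([C@@H]3OC[C@@H]4[C@H]3CO[C@H]4c3cc(OC)c(O[Si](C(C)C)(C(C)C)C(C)C)c(OC)c3)cc2OC)ccc1OCc1ccccc1 | intermediate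
20 | (7''R,8''S) primary alcohol, C7'' O-trimethylsilyl, ring C O-triisopropylsilyl, ring A O-benzyl | COc1cc([C@@H](O[Si](C)(C)C)[C@H](CO)Oc2ccc([C@@H]3OC[C@@H]4[C@H]3CO[C@H]4c3cc(OC)c(O[Si](C(C)C)(C(C)C)C(C)C)c(OC)c3)cc2OC)ccc1OCc1ccccc1 | intermediate
21 | ring A O-benzyl ether of the target | COc1cc([C@@H](O)[C@H](CO)Oc2ccc([C@@H]3OC[C@@H]4[C@H]3CO[C@H]4c3cc(OC)c(O)c(OC)c3)cc2OC)ccc1OCc1ccccc1 | intermediate
22 | (1R,2S)-1-(4-hydroxy-3-methoxyphenyl)-2-{4-[(1R,3aS,4R,6aS)-4-(4-hydroxy-3,5-dimethoxyphenyl)tetrahydro-1H,3H-furo[3,4-c]furan-1-yl]-2-methoxyphenoxy}propane-1,3-diol | COc1cc([C@@H](O)[C@H](CO)Oc2ccc([C@@H]3OC[C@@H]4[C@H]3CO[C@H]4c3cc(OC)c(O)c(OC)c3)cc2OC)ccc1O | target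

**Step count**
Total step count: 15. Longest linear sequence: 12 (steps 3–9 and 11–15, from sinapic acid).

**Steps most likely to fail**

Step 8. What may go wrong:
- The C8 radical may be captured by a second titanium centre before it cyclises, and β-elimination then leads to deoxygenation.
- The benzyl–titanium bond may be protonated before iodine arrives.
- Facial selectivity in the closure at C7' may be poor.

The fallback sets out from 10, returns at 13, keeps the radical C8–C8' bond formation and separates the second ring closure from it. Compound 10 is cyclised with Cp2TiCl as before, but the mixture is quenched with aqueous NaH2PO4 to give the 2-aryl-4-benzyl-3-(hydroxymethyl)oxolane F1. Bu4NF then frees the syringyl phenol F2. Ag2O in CH2Cl2 oxidises this 4-alkyl-2,6-dimethoxyphenol to the para-quinone methide F3. The C9 hydroxyl adds to F3 in a conjugate 1,6-manner from the open face and gives the furofuran phenol F4. TIPSCl and imidazole convert F4 back to 13.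

Step 12. What may go wrong:
- The aryloxy and neighbouring methoxy oxygens may compete for magnesium and erode anti and facial selectivity.
- Retro-aldol equilibration may occur before silyl trapping.

The fallback sets out from 14, returns at 21 and replaces the anti-aldol by the boron syn-aldol followed by inversion at C7''. (R)-4-Benzyloxazolidin-2-one is acylated with 16 to the enantiomeric bromoacetyl imide F5. F5 alkylates 14 (K2CO3, acetone) to the (R)-aryloxyacetyl imide F6. The boron enolate (Bu2BOTf, i-Pr2NEt, CH2Cl2, −78 °C) adds to 1 to give the (2R,3S) syn adduct F7, in which C8'' is correct and C7'' is epimeric. LiBH4 gives the threo diol F8, and TBSCl with imidazole silylates the primary hydroxyl to the mono-silyl ether F9. A Mitsunobu reaction (4-nitrobenzoic acid, PPh3, DIAD) inverts C7'' to the erythro nitrobenzoate F10. K2CO3 in MeOH releases the erythro alcohol F11, and Bu4NF with AcOH removes both silyl groups to reach 21.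

Step 7. What may go wrong:
- The very electron-rich cinnamyl bromide may ionise or polymerise before it is alkylated.
- The base may induce epoxide migration in the alkoxide of 4.

The fallback sets out from 8 (together with 4), returns at 10 and avoids both the bromide and the free alkoxide. Methyl chloroformate and pyridine convert 8 into the storable cinnamyl methyl carbonate F12. The zinc alkoxide of 4 (Et2Zn, 0.5 equiv) is then allylated under zerovalent palladium catalysis generated from Pd(OAc)2 and 2-(di-tert-butylphosphino)biphenyl in THF. This is a Tsuji–Trost-type etherification, in which the π-allyl complex is attacked at its unsubstituted terminus and gives the linear (E)-ether 10.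

**Further compounds**
F1 | step 8 | 2-aryl-4-(3,5-dimethoxy-4-triisopropylsilyloxybenzyl)-3-(hydroxymethyl)oxolane | COc1cc([C@@H]2OC[C@@H](Cc3cc(OC)c(O[Si](C(C)C)(C(C)C)C(C)C)c(OC)c3)[C@H]2CO)ccc1OCc1ccccc1
F2 | step 8 | the same oxolane with free syringyl phenol | COc1cc([C@@H]2OC[C@@H](Cc3cc(OC)c(O)c(OC)c3)[C@H]2CO)ccc1OCc1ccccc1
F3 | step 8 | para-quinone methide of F2 | COc1cc([C@@H]2OC[C@@H](C=C3C=C(OC)C(=O)C(OC)=C3)[C@H]2CO)ccc1OCc1ccccc1
F4 | step 8 | exo,exo-furofuran with ring B O-benzyl and free ring C phenol | COc1cc([C@@H]2OC[C@@H]3[C@H]2CO[C@H]3c2cc(OC)c(O)c(OC)c2)ccc1OCc1ccccc1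
F5 | step 12 | (R)-4-benzyl-3-(2-bromoacetyl)oxazolidin-2-one | O=C1OC[C@@H](Cc2ccccc2)N1C(=O)CBr
F6 | step 12 | (R)-4-benzyl-3-(aryloxyacetyl)oxazolidin-2-one, aryl = ring B of 14 | COc1cc([C@@H]2OC[C@@H]3[C@H]2CO[C@H]3c2cc(OC)c(O[Si](C(C)C)(C(C)C)C(C)C)c(OC)c2)ccc1OCC(=O)N1[C@H](Cc2ccccc2)COC1=O
F7 | step 12 | (2R,3S) syn-aldol adduct on the (R)-auxiliary | COc1cc([C@H](O)[C@H](C(=O)N2[C@H](Cc3ccccc3)COC2=O)Oc2ccc([C@@H]3OC[C@@H]4[C@H]3CO[C@H]4c3cc(OC)c(O[Si](C(C)C)(C(C)C)C(C)C)c(OC)c3)cc2OC)ccc1OCc1ccccc1
F8 | step 12 | (7''S,8''S) threo diol, ring C O-triisopropylsilyl, ring A O-benzyl | COc1cc([C@H](O)[C@H](CO)Oc2ccc([C@@H]3OC[C@@H]4[C@H]3CO[C@H]4c3cc(OC)c(O[Si](C(C)C)(C(C)C)C(C)C)c(OC)c3)cc2OC)ccc1OCc1ccccc1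
F9 | step 12 | C9'' O-tert-butyldimethylsilyl ether of F8 | COc1cc([C@H](O)[C@H](CO[Si](C)(C)C(C)(C)C)Oc2ccc([C@@H]3OC[C@@H]4[C@H]3CO[C@H]4c3cc(OC)c(O[Si](C(C)C)(C(C)C)C(C)C)c(OC)c3)cc2OC)ccc1OCc1ccccc1
F10 | step 12 | (7''R,8''S) erythro 4-nitrobenzoate | COc1cc([C@@H](OC(=O)c2ccc(cc2)[N+](=O)[O-])[C@H](CO[Si](C)(C)C(C)(C)C)Oc2ccc([C@@H]3OC[C@@H]4[C@H]3CO[C@H]4c3cc(OC)c(O[Si](C(C)C)(C(C)C)C(C)C)c(OC)c3)cc2OC)ccc1OCc1ccccc1
F11 | step 12 | (7''R,8''S) erythro alcohol, C9'' O-tert-butyldimethylsilyl, ring C O-triisopropylsilyl | COc1cc([C@@H](O)[C@H](CO[Si](C)(C)C(C)(C)C)Oc2ccc([C@@H]3OC[C@@H]4[C@H]3CO[C@H]4c3cc(OC)c(O[Si](C(C)C)(C(C)C)C(C)C)c(OC)c3)cc2OC)ccc1OCc1ccccc1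
F12 | step 7 | (E)-3-[3,5-dimethoxy-4-(triisopropylsilyloxy)phenyl]prop-2-enyl methyl carbonate | COC(=O)OC/C=C/c1cc(OC)c(O[Si](C(C)C)(C(C)C)C(C)C)c(OC)c1
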